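## Retrosynthetic overview

1. Endgame: the diformylphloroglucinol is unmasked last from a 2,4,6-trimethoxyphenyl group (dibromination, Br/Li exchange–formylation, thiolate demethylation); the C4 carbinol comes from equatorial MeLi addition to a C4 ketone; the benzylic C–C bond comes from A(1,3)-controlled SN1 methallylation of an aryl carbinol made from a C1 aldehyde (eudesmane numbering: ring A = C1–C5 and C10, ring B = C5–C10, C11 = carbinol carbon on C7).
2. Ring B is not made as a six-membered ring: it arises from the cyclobutane C5–C8–C9–C10 of a bicyclo[4.2.0]octan-2-one by a two-atom ring expansion (retro-aldol cleavage of C5–C8, then 6-endo Michael closure C5–C6) that inserts C6 and C7 of an alkenyl group carried on C8, and ends as the C8 enol triflate.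
3. Enabling feature: the ring-A carbonyl C4 is β to the cyclobutanol oxygen on C8 through C5 (O=C4–C5–C8–O), so the strained C5–C8 bond cleaves to the C4/C5 enolate, and the 1-alkenyl group on C8 (C7=C6H2, with C11 already on C7) becomes the vinyl ketone onto which C5 recloses.
4. The cyclobutane comes from a head-to-head enone–allene [2+2] photocycloaddition on ring A, which sets the quaternary C10 anti to the C1 substituent; ring A with its C1 stereocentre comes from 4-(hydroxymethyl)cyclohexanone by chiral-base desymmetrisation and two Saegusa–Ito oxidations.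
5. Ring order: ring A (from the starting cyclohexanone), then the cyclobutane (photochemical), then ring B (step 10, four- to six-membered); the aromatic ring is attached afterwards.

Key step: step 10

Assumption: the chiral lithium amide in step 2 shows the sense of induction known for 4-substituted cyclohexanones ((R,R)-base giving the (S)-enol silane); if the sense were opposite, the (S,S)-base would be used.

Remark: the stereocentres at C8 in 13–15 and at the carbinol carbon of 26 are destroyed again in steps 10 and 15; the expected major epimers are drawn and either epimer serves.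

## Route

Step 1
Reactants: 1 4-(hydroxymethyl)cyclohexan-1-one
Product: 2 4-[(benzyloxy)methyl]cyclohexan-1-one
Conditions: BnOC(=NH)CCl3, TfOH (cat.), CH2Cl2/cyclohexane, 0 °C to rt
Reagents that add atoms: benzyl 2,2,2-trichloroacetimidate N=C(OCc1ccccc1)C(Cl)(Cl)Cl
Why: Acid-catalysed O-benzylation with the trichloroacetimidate should protect the primary alcohol without the basic conditions that would enolise the ketone, and no stereocentre is formed.

Step 2
Reactants: 2 4-[(benzyloxy)methyl]cyclohexan-1-one
Product: 4 (S)-4-[(benzyloxy)methyl]cyclohex-2-en-1-one, via silyl enol ether 3 (not isolated)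
Conditions: (R,R)-[PhCH(CH3)]2NLi (from the amine and n-BuLi), Me3SiCl (in situ quench), THF, −100 °C; then Pd(OAc)2 (1.0 equiv), MeCN, rt
Reagents that add atoms: none
Why: Enantioselective deprotonation of the prochiral ketone by the chiral lithium amide base should remove one of the two enantiotopic axial α-protons and so fix the C1 stereocentre as the (S)-enol silane, and Saegusa–Ito oxidation then places the enone double bond on that side.

Step 3
Reactants: 4 (S)-4-[(benzyloxy)methyl]cyclohex-2-en-1-one
Product: 6 (S)-4-[(benzyloxy)methyl]-3-methylcyclohex-2-en-1-one, via silyl enol ether 5 (not isolated)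
Conditions: MeMgBr, CuBr·SMe2 (10 mol%), Me3SiCl, THF, −78 °C; then Pd(OAc)2 (1.0 equiv), MeCN, rt
Reagents that add atoms: methylmagnesium bromide C[Mg]Br
Why: Copper-catalysed conjugate addition of the methyl Grignard reagent with enol silane trapping, followed by a second Saegusa–Ito oxidation, should install the β-methyl group and regenerate the enone, the C1 stereocentre being untouched and the transient methyl-bearing centre returning to sp2.

Step 4
Reactants: 6 (S)-4-[(benzyloxy)methyl]-3-methylcyclohex-2-en-1-one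
Product: 7 cis-fused 5-[(benzyloxy)methyl]-6-methyl-8-methylidenebicyclo[4.2.0]octan-2-one
Conditions: allene (excess), hν (λ > 300 nm, Pyrex), CH2Cl2, −78 °C; then basic Al2O3
Reagents that add atoms: propadiene C=C=C
Why: The enone–allene [2+2] photocycloaddition should give the head-to-head methylenecyclobutane (allene central carbon on the enone α-carbon C5), the allene adding to the face of C10 anti to the neighbouring benzyloxymethyl group so that the angular methyl is cis to it, and alumina should epimerise any trans-fused adduct at C5 to the cis-fused ketone.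

Step 5
Reactants: 7 cis-fused 5-[(benzyloxy)methyl]-6-methyl-8-methylidenebicyclo[4.2.0]octan-2-one
Product: 8 5'-[(benzyloxy)methyl]-6'-methyl-8'-methylidenespiro[1,3-dioxolane-2,2'-bicyclo[4.2.0]octane]
Conditions: Me3SiOCH2CH2OSiMe3, Me3SiOTf (cat.), CH2Cl2, −78 to −20 °C
Reagents that add atoms: 1,2-bis(trimethylsilyloxy)ethane C[Si](C)(C)OCCO[Si](C)(C)C
Why: Aprotic low-temperature ketalisation with the bis-silyl glycol should mask the C4 ketone while avoiding the acid-mediated 1,2-acyl shift (Cargill rearrangement) of the β,γ-unsaturated ketone, with no change at any stereocentre.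

Step 6
Reactants: 8 5'-[(benzyloxy)methyl]-6'-methyl-8'-methylidenespiro[1,3-dioxolane-2,2'-bicyclo[4.2.0]octane]
Product: 9 5'-[(benzyloxy)methyl]-6'-methylspiro[1,3-dioxolane-2,2'-bicyclo[4.2.0]octan]-8'-one
Conditions: O3, CH2Cl2, −78 °C; then Me2S, −78 °C to rt
Reagents that add atoms: ozone [O-][O+]=O
Why: Ozonolysis of the exocyclic 1,1-disubstituted alkene should give the cyclobutanone, the ketal at C4 preventing formation of an acidic and ring-opening-prone cyclobutanone 1,3-diketone.

Step 7
Reactants: 10 3-hydroxy-3-methylbutan-2-one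
Product: 11 (E)-N'-(3-hydroxy-3-methylbutan-2-ylidene)-2,4,6-tri(propan-2-yl)benzenesulfonohydrazide
Conditions: 2,4,6-(i-Pr)3C6H2SO2NHNH2, MeOH, rt
Reagents that add atoms: 2,4,6-triisopropylbenzenesulfonohydrazide NNS(=O)(=O)c1c(C(C)C)cc(C(C)C)cc1C(C)C
Why: Condensation of the methyl ketone with the arenesulfonylhydrazide should give the hydrazone required for a Shapiro reaction, in which only the methyl group can be deprotonated.

Step 8
Reactants: 11 trisylhydrazone of 3-hydroxy-3-methylbutan-2-one; 9 cyclobutanone ketal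
Product: 14 bis(triethylsilyl) ether of the 8'-alkenyl cyclobutanol ketal, via vinyllithium 12 (not isolated), via dilithium dialkoxide 13 (not isolated)
Conditions: 11 (1.5 equiv), n-BuLi (3.0 equiv per 11), THF, −78 to 0 °C; then 9, −78 °C; then Et3SiOTf (excess), −78 to 0 °C
Reagents that add atoms: triethylsilyl trifluoromethanesulfonate CC[Si](CC)(CC)OS(=O)(=O)C(F)(F)F
Why: The Shapiro reaction should give the 2-lithio allylic alkoxide (its O–Li group cannot leave, so no allene is formed), which adds to the strained cyclobutanone from its convex face before both tertiary alkoxides are silylated, the configuration of the new C8 centre being immaterial.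

Step 9
Reactants: 14 bis(triethylsilyl) ether of the 8'-alkenyl cyclobutanol ketal
Product: 15 5-[(benzyloxy)methyl]-6-methyl-8-[(triethylsilyl)oxy]-8-{3-methyl-3-[(triethylsilyl)oxy]but-1-en-2-yl}bicyclo[4.2.0]octan-2-one
Conditions: pyridinium p-toluenesulfonate (cat.), acetone/H2O, 40 °C
Reagents that add atoms: water O
Why: Mild acid-catalysed ketal hydrolysis should free the hindered C4 ketone while the tertiary triethylsilyl ethers and the benzyl ether survive, giving a β-silyloxy ketone that cannot yet undergo retro-aldol cleavage.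

Step 10
Reactants: 15 5-[(benzyloxy)methyl]-6-methyl-8-[(triethylsilyl)oxy]-8-{3-methyl-3-[(triethylsilyl)oxy]but-1-en-2-yl}bicyclo[4.2.0]octan-2-one
Product: 19 cis-fused 8-[(benzyloxy)methyl]-3-(2-hydroxypropan-2-yl)-8a-methyl-5-oxo-1,4,4a,5,6,7,8,8a-octahydronaphthalen-2-yl trifluoromethanesulfonate, via bis-alkoxide 16 (not isolated), via ring-opened enolate 17 (not isolated), via decalin enolate 18 (not isolated)
Conditions: (Me2N)3S+ Me3SiF2− (2.2 equiv), THF, −20 °C to rt; then PhNTf2 (1.2 equiv), −78 to 0 °C; aq. NH4Cl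
Reagents that add atoms: N-phenylbis(trifluoromethanesulfonimide) O=S(=O)(N(c1ccccc1)S(=O)(=O)C(F)(F)F)C(F)(F)F
Why: Fluoride removes both triethylsilyl groups, and the cyclobutanolate on C8, which is β to the C4 carbonyl through C5, should undergo strain-driven retro-aldol cleavage of the C5–C8 bond (the fragmentation step of the de Mayo reaction) to the C4/C5 enolate and the vinyl ketone C8(=O)–C7(=C6H2). The enolate carbon C5 then closes ring B on C6 by a 6-endo-trig intramolecular Michael addition, so that the four-membered ring C5–C8–C9–C10 is enlarged by the alkenyl carbons C6 and C7; overall this is an alkoxide-driven 1,3-shift of a 1-alkenylcyclobutanol, closest to the de Mayo retro-aldol sequence and to the alkoxide-accelerated two-carbon ring enlargements of vinylcyclobutanols. The Michael addition produces the C8 enolate regiospecifically, and O-sulfonylation with PhNTf2 fixes it as the C7=C8 enol triflate, which marks C8 for deoxygenation beside the untouched C4 ketone. The only new stereocentre is C5: bond formation along the enolate π-axis anti to the pseudo-axial angular methyl in a chair-like transition state should give the cis-fused decalin, and because C5 is α to the C4 ketone it is corrected by equilibration in step 12, while C1 and C10 are not involved and C7 and C8 are sp2 in the product. The selectivity needed is cleavage of C5–C8 only (the one strained bond aligned with the C4 carbonyl), cyclisation through C5 and not C3 (the retro-aldol generates the C5 enolate directly and the aprotic medium limits proton transfer) and retention of the C11 oxygen (as a free alkoxide it cannot leave by E1cB elimination, and retro-aldol loss of acetone is not possible from the enolate).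

Step 11
Reactants: 19 cis-fused enol triflate
Product: 20 cis-fused 4-[(benzyloxy)methyl]-7-(2-hydroxypropan-2-yl)-4a-methyl-3,4,4a,5,8,8a-hexahydronaphthalen-1(2H)-one
Conditions: Pd(OAc)2 (5 mol%), PPh3 (10 mol%), HCO2H, n-Bu3N, DMF, 60 °C
Reagents that add atoms: none
Why: Palladium-catalysed formate reduction of the enol triflate should replace the C8 oxygen by hydrogen and leave the C7=C8 alkene, the C4 ketone and the tertiary alcohol untouched.

Step 12
Reactants: 20 cis-fused 4-[(benzyloxy)methyl]-7-(2-hydroxypropan-2-yl)-4a-methyl-3,4,4a,5,8,8a-hexahydronaphthalen-1(2H)-one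
Product: 22 trans-fused 4-(hydroxymethyl)-7-(2-hydroxypropan-2-yl)-4a-methyloctahydronaphthalen-1(2H)-one, via trans-fused ketone 21 (not isolated)
Conditions: NaOMe (cat.), MeOH, rt; AcOH to neutral; then H2 (1 atm), Pd/C, MeOH/EtOAc, rt
Reagents that add atoms: none
Why: Base equilibration through the C4 enolate should convert the cis-fused ketone into the more stable trans-fused decalone (C5–H anti to the angular methyl), and catalytic hydrogenation should then deliver hydrogen to the trisubstituted alkene from the face opposite the axial angular methyl, which places the hydroxyisopropyl group equatorial at C7, while hydrogenolysing the benzyl ether.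

Step 13
Reactants: 22 trans-fused 4-(hydroxymethyl)-7-(2-hydroxypropan-2-yl)-4a-methyloctahydronaphthalen-1(2H)-one
Product: 23 trans-fused 6-(2-hydroxypropan-2-yl)-8a-methyl-4-oxodecahydronaphthalene-1-carbaldehyde
Conditions: Dess–Martin periodinane, CH2Cl2, 0 °C to rt
Reagents that add atoms: none
Why: Dess–Martin oxidation should convert the primary alcohol into the aldehyde under near-neutral conditions that neither touch the tertiary alcohol nor epimerise C1.

Step 14
Reactants: 24 1,3,5-trimethoxybenzene; 23 keto aldehyde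
Product: 26 4-[hydroxy(2,4,6-trimethoxyphenyl)methyl]-7-(2-hydroxypropan-2-yl)-4a-methyloctahydronaphthalen-1(2H)-one, via aryllithium 25 (not isolated)
Conditions: 24 (3 equiv), n-BuLi, THF, 0 °C to rt; then 23, THF, −78 °C
Reagents that add atoms: none
Why: Directed ortho-lithiation between two methoxy groups should give 2,4,6-trimethoxyphenyllithium, which adds to the aldehyde far faster than to the hindered C4 ketone (one equivalent is consumed by the tertiary hydroxyl), the carbinol configuration (Felkin–Anh product drawn) being irrelevant because this centre is ionised in step 15.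

Step 15
Reactants: 26 aryl carbinol
Product: 27 7-(2-hydroxypropan-2-yl)-4a-methyl-4-[(1R)-3-methyl-1-(2,4,6-trimethoxyphenyl)but-3-en-1-yl]octahydronaphthalen-1(2H)-one
Conditions: CH2=C(CH3)CH2SiMe3 (5 equiv), BF3·OEt2 (20 mol%), CH2Cl2, −78 to −40 °C
Reagents that add atoms: trimethyl(2-methylallyl)silane CC(=C)C[Si](C)(C)C
Why: SN1 substitution through the 2,4,6-trimethoxybenzylic cation with Hosomi–Sakurai capture by the methallylsilane should form the benzylic C–C bond, the stereocentre being set by A(1,3) strain: the C1–H lies in the cation plane next to an ortho-methoxy group and the nucleophile attacks anti to the quaternary C10, which corresponds to the required configuration.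

Step 16
Reactants: 27 methallylated ketone
Product: 28 7-(2-hydroxypropan-2-yl)-4a-methyl-4-[(1R)-3-methyl-1-(2,4,6-trimethoxyphenyl)butyl]octahydronaphthalen-1(2H)-one
Conditions: H2 (1 atm), Pd/C, EtOAc, rt
Reagents that add atoms: none
Why: Catalytic hydrogenation of the 1,1-disubstituted alkene should complete the isobutyl group without creating a stereocentre.

Step 17
Reactants: 28 C4 ketone
Product: 29 7-(2-hydroxypropan-2-yl)-1,4a-dimethyl-4-[(1R)-3-methyl-1-(2,4,6-trimethoxyphenyl)butyl]decahydronaphthalen-1-ol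
Conditions: MeLi (4 equiv), Et2O/THF, −78 to 0 °C
Reagents that add atoms: methyllithium [Li]C
Why: 1,2-Addition of methyllithium to the C4 ketone should occur from the equatorial direction, because axial approach is blocked by the 1,3-syn-axial angular methyl group, giving the axial tertiary alcohol cis to that methyl group.

Step 18
Reactants: 29 trimethoxyaryl diol
Product: 30 4-[(1R)-1-(3,5-dibromo-2,4,6-trimethoxyphenyl)-3-methylbutyl]-7-(2-hydroxypropan-2-yl)-1,4a-dimethyldecahydronaphthalen-1-ol
Conditions: N-bromosuccinimide (2.1 equiv), MeCN, 0 °C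
Reagents that add atoms: N-bromosuccinimide O=C1CCC(=O)N1Br
Why: Electrophilic aromatic bromination should take place at the two remaining ring positions, each activated by two flanking methoxy groups, under neutral conditions that spare the tertiary alcohols.

Step 19
Reactants: 30 dibromide
Product: 32 5-{(1R)-1-[4-hydroxy-6-(2-hydroxypropan-2-yl)-4,8a-dimethyldecahydronaphthalen-1-yl]-3-methylbutyl}-2,4,6-trimethoxybenzene-1,3-dicarbaldehyde, via dilithioarene 31 (not isolated)
Conditions: t-BuLi (9 equiv), THF, −78 °C; then DMF (excess), −78 to 0 °C; aq. NH4Cl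
Reagents that add atoms: N,N-dimethylformamide CN(C)C=O
Why: Double bromine–lithium exchange (after deprotonation of the two hydroxyl groups) followed by Bouveault formylation with DMF should introduce both aldehydes without acid, the hemiaminal alkoxides masking the formyl groups until work-up.

Step 20
Reactants: 32 trimethoxy dialdehyde
Product: 33 5-{(1R)-1-[4-hydroxy-6-(2-hydroxypropan-2-yl)-4,8a-dimethyldecahydronaphthalen-1-yl]-3-methylbutyl}-2,4,6-trihydroxybenzene-1,3-dicarbaldehyde (target)
Conditions: NaSEt (excess), DMF, 110 °C; then dilute aq. HCl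
Reagents that add atoms: none
Why: SN2 demethylation by the thiolate should cleave all three aryl methyl ethers, each phenoxide being a good leaving group because of an ortho- or para-formyl group, under basic conditions that the two tertiary alcohols tolerate.

## Compound list

1 | 4-(hydroxymethyl)cyclohexan-1-one | OCC1CCC(=O)CC1 | starting material
2 | 4-[(benzyloxy)methyl]cyclohexan-1-one | O=C1CCC(COCc2ccccc2)CC1 | intermediate
3 | (S)-{[4-((benzyloxy)methyl)cyclohex-1-en-1-yl]oxy}trimethylsilane | O(Cc1ccccc1)C[C@H]1CCC(O[Si](C)(C)C)=CC1 | intermediate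
4 | (S)-4-[(benzyloxy)methyl]cyclohex-2-en-1-one | O(Cc1ccccc1)C[C@H]1CCC(=O)C=C1 | intermediate
5 | {[trans-4-((benzyloxy)methyl)-3-methylcyclohex-1-en-1-yl]oxy}trimethylsilane (4S; methyl trans to the benzyloxymethyl group) | O(Cc1ccccc1)C[C@H]1CCC(O[Si](C)(C)C)=C[C@@H]1C | intermediate
6 | (S)-4-[(benzyloxy)methyl]-3-methylcyclohex-2-en-1-one | O(Cc1ccccc1)C[C@H]1CCC(=O)C=C1C | intermediate
7 | cis-fused 5-[(benzyloxy)methyl]-6-methyl-8-methylidenebicyclo[4.2.0]octan-2-one (cyclobutane anti to the benzyloxymethyl group, 6-methyl cis to it) | O(Cc1ccccc1)C[C@H]1CCC(=O)[C@@H]2C(=C)C[C@]12C | intermediate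
8 | 5'-[(benzyloxy)methyl]-6'-methyl-8'-methylidenespiro[1,3-dioxolane-2,2'-bicyclo[4.2.0]octane] (stereochemistry as in 7) | O(Cc1ccccc1)C[C@H]1CCC3(OCCO3)[C@@H]2C(=C)C[C@]12C | intermediate
9 | 5'-[(benzyloxy)methyl]-6'-methylspiro[1,3-dioxolane-2,2'-bicyclo[4.2.0]octan]-8'-one (stereochemistry as in 7) | O(Cc1ccccc1)C[C@H]1CCC3(OCCO3)[C@@H]2C(=O)C[C@]12C | intermediate
10 | 3-hydroxy-3-methylbutan-2-one | CC(=O)C(C)(C)O | starting material
11 | (E)-N'-(3-hydroxy-3-methylbutan-2-ylidene)-2,4,6-tri(propan-2-yl)benzenesulfonohydrazide | C/C(=N\NS(=O)(=O)c1c(C(C)C)cc(C(C)C)cc1C(C)C)C(C)(C)O | intermediate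
12 | lithium 3-lithio-2-methylbut-3-en-2-olate | [Li]C(=C)C(C)(C)O[Li] | intermediate
13 | dilithium dialkoxide from addition of 12 to the cyclobutanone of 9 (alkenyl group on the convex face) | O(Cc1ccccc1)C[C@H]1CCC3(OCCO3)[C@@H]2[C@@](O[Li])(C(=C)C(C)(C)O[Li])C[C@]12C | intermediate
14 | 5'-[(benzyloxy)methyl]-6'-methyl-8'-[(triethylsilyl)oxy]-8'-{3-methyl-3-[(triethylsilyl)oxy]but-1-en-2-yl}spiro[1,3-dioxolane-2,2'-bicyclo[4.2.0]octane] | O(Cc1ccccc1)C[C@H]1CCC3(OCCO3)[C@@H]2[C@@](O[Si](CC)(CC)CC)(C(=C)C(C)(C)O[Si](CC)(CC)CC)C[C@]12C | intermediate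
15 | 5-[(benzyloxy)methyl]-6-methyl-8-[(triethylsilyl)oxy]-8-{3-methyl-3-[(triethylsilyl)oxy]but-1-en-2-yl}bicyclo[4.2.0]octan-2-one | O(Cc1ccccc1)C[C@H]1CCC(=O)[C@@H]2[C@@](O[Si](CC)(CC)CC)(C(=C)C(C)(C)O[Si](CC)(CC)CC)C[C@]12C | intermediate
16 | bis[tris(dimethylamino)sulfonium] salt of the doubly desilylated cyclobutanolate of 15 | O(Cc1ccccc1)C[C@H]1CCC(=O)[C@@H]2[C@@]([O-])(C(=C)C(C)(C)[O-])C[C@]12C.CN(C)[S+](N(C)C)N(C)C.CN(C)[S+](N(C)C)N(C)C | intermediate
17 | ring-opened cyclohexanone enolate carrying the 4-methyl-3-methylidene-4-oxido-2-oxopentyl chain on the methyl-bearing quaternary carbon (bis[tris(dimethylamino)sulfonium] salt) | O(Cc1ccccc1)C[C@H]1CCC([O-])=C[C@]1(C)CC(=O)C(=C)C(C)(C)[O-].CN(C)[S+](N(C)C)N(C)C.CN(C)[S+](N(C)C)N(C)C | intermediate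
18 | cis-fused decalin enolate–alkoxide formed by the Michael closure (bis[tris(dimethylamino)sulfonium] salt) | O(Cc1ccccc1)C[C@H]1CCC(=O)[C@@H]2CC(C(C)(C)[O-])=C([O-])C[C@]12C.CN(C)[S+](N(C)C)N(C)C.CN(C)[S+](N(C)C)N(C)C | intermediate
19 | cis-fused 8-[(benzyloxy)methyl]-3-(2-hydroxypropan-2-yl)-8a-methyl-5-oxo-1,4,4a,5,6,7,8,8a-octahydronaphthalen-2-yl trifluoromethanesulfonate | O(Cc1ccccc1)C[C@H]1CCC(=O)[C@@H]2CC(C(C)(C)O)=C(OS(=O)(=O)C(F)(F)F)C[C@]12C | intermediate
20 | cis-fused 4-[(benzyloxy)methyl]-7-(2-hydroxypropan-2-yl)-4a-methyl-3,4,4a,5,8,8a-hexahydronaphthalen-1(2H)-one | O(Cc1ccccc1)C[C@H]1CCC(=O)[C@@H]2CC(C(C)(C)O)=CC[C@]12C | intermediate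
21 | trans-fused 4-[(benzyloxy)methyl]-7-(2-hydroxypropan-2-yl)-4a-methyl-3,4,4a,5,8,8a-hexahydronaphthalen-1(2H)-one | O(Cc1ccccc1)C[C@H]1CCC(=O)[C@H]2CC(C(C)(C)O)=CC[C@]12C | intermediate
22 | trans-fused 4-(hydroxymethyl)-7-(2-hydroxypropan-2-yl)-4a-methyloctahydronaphthalen-1(2H)-one (both substituents equatorial and cis to the angular methyl) | OC[C@H]1CCC(=O)[C@H]2C[C@@H](C(C)(C)O)CC[C@]12C | intermediate
23 | trans-fused 6-(2-hydroxypropan-2-yl)-8a-methyl-4-oxodecahydronaphthalene-1-carbaldehyde | O=C[C@H]1CCC(=O)[C@H]2C[C@@H](C(C)(C)O)CC[C@]12C | intermediate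
24 | 1,3,5-trimethoxybenzene | COc1cc(OC)cc(OC)c1 | starting material
25 | (2,4,6-trimethoxyphenyl)lithium | COc1cc(OC)c([Li])c(OC)c1 | intermediate
26 | 4-[hydroxy(2,4,6-trimethoxyphenyl)methyl]-7-(2-hydroxypropan-2-yl)-4a-methyloctahydronaphthalen-1(2H)-one | O[C@@H](c1c(OC)cc(OC)cc1OC)[C@H]1CCC(=O)[C@H]2C[C@@H](C(C)(C)O)CC[C@]12C | intermediate
27 | 7-(2-hydroxypropan-2-yl)-4a-methyl-4-[(1R)-3-methyl-1-(2,4,6-trimethoxyphenyl)but-3-en-1-yl]octahydronaphthalen-1(2H)-one | CC(=C)C[C@@H](c1c(OC)cc(OC)cc1OC)[C@H]1CCC(=O)[C@H]2C[C@@H](C(C)(C)O)CC[C@]12C | intermediate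
28 | 7-(2-hydroxypropan-2-yl)-4a-methyl-4-[(1R)-3-methyl-1-(2,4,6-trimethoxyphenyl)butyl]octahydronaphthalen-1(2H)-one | CC(C)C[C@@H](c1c(OC)cc(OC)cc1OC)[C@H]1CCC(=O)[C@H]2C[C@@H](C(C)(C)O)CC[C@]12C | intermediate
29 | 7-(2-hydroxypropan-2-yl)-1,4a-dimethyl-4-[(1R)-3-methyl-1-(2,4,6-trimethoxyphenyl)butyl]decahydronaphthalen-1-ol | CC(C)C[C@@H](c1c(OC)cc(OC)cc1OC)[C@H]1CC[C@@](C)(O)[C@H]2C[C@@H](C(C)(C)O)CC[C@]12C | intermediate
30 | 4-[(1R)-1-(3,5-dibromo-2,4,6-trimethoxyphenyl)-3-methylbutyl]-7-(2-hydroxypropan-2-yl)-1,4a-dimethyldecahydronaphthalen-1-ol | CC(C)C[C@@H](c1c(OC)c(Br)c(OC)c(Br)c1OC)[C@H]1CC[C@@](C)(O)[C@H]2C[C@@H](C(C)(C)O)CC[C@]12C | intermediate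
31 | 3,5-dilithioaryl dilithium dialkoxide derived from 30 | CC(C)C[C@@H](c1c(OC)c([Li])c(OC)c([Li])c1OC)[C@H]1CC[C@@](C)(O[Li])[C@H]2C[C@@H](C(C)(C)O[Li])CC[C@]12C | intermediate
32 | 5-{(1R)-1-[4-hydroxy-6-(2-hydroxypropan-2-yl)-4,8a-dimethyldecahydronaphthalen-1-yl]-3-methylbutyl}-2,4,6-trimethoxybenzene-1,3-dicarbaldehyde | CC(C)C[C@@H](c1c(OC)c(C=O)c(OC)c(C=O)c1OC)[C@H]1CC[C@@](C)(O)[C@H]2C[C@@H](C(C)(C)O)CC[C@]12C | intermediate
33 | 5-{(1R)-1-[4-hydroxy-6-(2-hydroxypropan-2-yl)-4,8a-dimethyldecahydronaphthalen-1-yl]-3-methylbutyl}-2,4,6-trihydroxybenzene-1,3-dicarbaldehyde (ring stereochemistry as in the SMILES) | CC(C)C[C@@H](c1c(O)c(C=O)c(O)c(C=O)c1O)[C@H]1CC[C@@](C)(O)[C@H]2C[C@@H](C(C)(C)O)CC[C@]12C | target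

## Summary and risks

Total step count: 20. Longest linear sequence: 19 steps (steps 1–6 and 8–20; step 7 prepares the hydrazone 11).

Steps most likely to fail:

**Step 10.** After the retro-aldol opening, intermolecular Michael addition (oligomerisation of the vinyl ketone) or proton transfer that scrambles the enolates could outrun ring closure and regiospecific triflation. The fallback sets out from 15 and returns at 22. Desilylation of 15 with Bu4NF buffered with AcOH in THF should give, by retro-aldol opening of the freed cyclobutanol, the isolable ring-opened keto enone 4-[(benzyloxy)methyl]-3-(4-hydroxy-4-methyl-3-methylidene-2-oxopentyl)-3-methylcyclohexan-1-one F1. Pyrrolidine/AcOH (enamine-mediated intramolecular Michael addition under equilibrating conditions) should then close ring B to the trans-fused diketone 4-[(benzyloxy)methyl]-7-(2-hydroxypropan-2-yl)-4a-methyloctahydronaphthalene-1,6-dione F2, with the hydroxyisopropyl group equatorial. The C8 carbonyl, the only β-hydroxy ketone, is reduced by hydroxyl-directed hydride delivery with Me4NBH(OAc)3 (Evans–Saksena reduction) to 4-[(benzyloxy)methyl]-6-hydroxy-7-(2-hydroxypropan-2-yl)-4a-methyloctahydronaphthalen-1(2H)-one F3. Its secondary alcohol is converted with 1,1'-thiocarbonyldiimidazole into the O-alkyl imidazole-1-carbothioate F4 and deoxygenated with Bu3SnH/AIBN (Barton–McCombie) to trans-fused 4-[(benzyloxy)methyl]-7-(2-hydroxypropan-2-yl)-4a-methyloctahydronaphthalen-1(2H)-one F5. Hydrogenolysis (H2, Pd/C) of F5 gives 22.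

**Step 15.** Capture of the planar benzylic cation could occur with low facial selectivity or with the sense opposite to the A(1,3) model, and loss of the C1 proton to a styrene could compete. The fallback sets out from 23 and returns at 28; it exchanges the roles of the two carbon groups, so the arene is the incoming group and the same model operates with the opposite topicity. Addition of 2-methylprop-1-enylmagnesium bromide to 23 (THF, −78 °C) should give the allylic alcohol 4-(1-hydroxy-3-methylbut-2-en-1-yl)-7-(2-hydroxypropan-2-yl)-4a-methyloctahydronaphthalen-1(2H)-one F6. Ionisation with catalytic Sc(OTf)3 in the presence of excess 24 should give, by Friedel–Crafts allylation at the secondary allylic terminus, 7-(2-hydroxypropan-2-yl)-4a-methyl-4-[3-methyl-1-(2,4,6-trimethoxyphenyl)but-2-en-1-yl]octahydronaphthalen-1(2H)-one F7. Hydrogenation (H2, Pd/C) of F7 gives 28.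

**Step 19.** The second bromine–lithium exchange could stay incomplete, and aryllithium intermediates could be protonated by the medium, so that formylation is only partial. The fallback sets out from 29 and returns at 32; it uses C–H lithiation instead of halogen–metal exchange. Directed ortho-lithiation of 29 (n-BuLi, TMEDA, THF, 0 °C) at a ring position between two methoxy groups and a DMF quench should give the mono-aldehyde 3-{(1R)-1-[4-hydroxy-6-(2-hydroxypropan-2-yl)-4,8a-dimethyldecahydronaphthalen-1-yl]-3-methylbutyl}-2,4,6-trimethoxybenzaldehyde F8. After in situ masking of this aldehyde as its α-amino alkoxide with lithium N,N,N'-trimethylethylenediamide, a second lithiation (n-BuLi) and DMF quench gives 32.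

Further compounds

F1 | step 10 | 4-[(benzyloxy)methyl]-3-(4-hydroxy-4-methyl-3-methylidene-2-oxopentyl)-3-methylcyclohexan-1-one | O(Cc1ccccc1)C[C@H]1CCC(=O)C[C@]1(C)CC(=O)C(=C)C(C)(C)O
F2 | step 10 | trans-fused 4-[(benzyloxy)methyl]-7-(2-hydroxypropan-2-yl)-4a-methyloctahydronaphthalene-1,6-dione | O(Cc1ccccc1)C[C@H]1CCC(=O)[C@H]2C[C@@H](C(C)(C)O)C(=O)C[C@]12C
F3 | step 10 | trans-fused 4-[(benzyloxy)methyl]-6-hydroxy-7-(2-hydroxypropan-2-yl)-4a-methyloctahydronaphthalen-1(2H)-one (axial hydroxyl drawn; its configuration is immaterial) | O(Cc1ccccc1)C[C@H]1CCC(=O)[C@H]2C[C@@H](C(C)(C)O)[C@@H](O)C[C@]12C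
F4 | step 10 | O-{5-[(benzyloxy)methyl]-3-(2-hydroxypropan-2-yl)-4a-methyl-8-oxodecahydronaphthalen-2-yl} 1H-imidazole-1-carbothioate | O(Cc1ccccc1)C[C@H]1CCC(=O)[C@H]2C[C@@H](C(C)(C)O)[C@@H](OC(=S)n3ccnc3)C[C@]12C
F5 | step 10 | trans-fused 4-[(benzyloxy)methyl]-7-(2-hydroxypropan-2-yl)-4a-methyloctahydronaphthalen-1(2H)-one | O(Cc1ccccc1)C[C@H]1CCC(=O)[C@H]2C[C@@H](C(C)(C)O)CC[C@]12C
F6 | step 15 | 4-(1-hydroxy-3-methylbut-2-en-1-yl)-7-(2-hydroxypropan-2-yl)-4a-methyloctahydronaphthalen-1(2H)-one (Felkin–Anh epimer drawn; the carbinol configuration is immaterial) | CC(C)=C[C@H](O)[C@H]1CCC(=O)[C@H]2C[C@@H](C(C)(C)O)CC[C@]12C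
F7 | step 15 | 7-(2-hydroxypropan-2-yl)-4a-methyl-4-[3-methyl-1-(2,4,6-trimethoxyphenyl)but-2-en-1-yl]octahydronaphthalen-1(2H)-one (benzylic configuration as in 28) | CC(C)=C[C@@H](c1c(OC)cc(OC)cc1OC)[C@H]1CCC(=O)[C@H]2C[C@@H](C(C)(C)O)CC[C@]12C
F8 | step 19 | 3-{(1R)-1-[4-hydroxy-6-(2-hydroxypropan-2-yl)-4,8a-dimethyldecahydronaphthalen-1-yl]-3-methylbutyl}-2,4,6-trimethoxybenzaldehyde | CC(C)C[C@@H](c1c(OC)cc(OC)c(C=O)c1OC)[C@H]1CC[C@@](C)(O)[C@H]2C[C@@H](C(C)(C)O)CC[C@]12C
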